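**Retrosynthetic overview** (disconnections listed in the order in which the bonds are made)
1. Aryl–CH2 bonds of the C-6 and C-8 prenyl groups: 2,4-dihydroxyacetophenone 1 and prenyl bromide 2 give, through the monoprenyl ketones 3 and 4, the diprenyl ketone 5 (phenolate C-prenylation, the laboratory counterpart of an aromatic prenyltransferase).
2. C-2–C-3 bond (Cβ–Cα of the chalcone): 5 and veratraldehyde 6 give, through aldol 7, the 2',4'-dihydroxychalcone 8 (Claisen–Schmidt). Rings A and B are bought.
3. O-1–C-2 bond: chalcone 8 is the open-chain biosynthetic precursor of flavanone 9. Ring C, the only ring made, is closed last by a catalyst-controlled 6-endo-trig oxa-Michael addition that copies chalcone isomerase and sets C-2 (S) in the same event.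
4. No protecting groups and no redox steps; three steps in all.

Assumption: IN0946 is taken to be exactly the structure of the SMILES, (2S)-7-hydroxy-3',4'-dimethoxy-6,8-diprenylflavanone.
Assumption: the quinidine-derived thiourea is taken to give the (2S) series. This is checked on the first run by chiral HPLC and CD (a 2S flavanone shows a positive Cotton effect near 330 nm and a negative one near 290 nm). If the sense is the opposite, the quinine-derived pseudoenantiomer is used under identical conditions.

**Route**

Step 1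
Reactants: 1 2,4-dihydroxyacetophenone; 2 prenyl bromide (1-bromo-3-methylbut-2-ene)
Product: 5 1-[2,4-dihydroxy-3,5-bis(3-methylbut-2-en-1-yl)phenyl]ethan-1-one, via 5-monoprenyl ketone 3 (not isolated), via 3-monoprenyl ketone 4 (not isolated)
Conditions: 2 (3.0 equiv, two portions), KOH (10% aq, 3.5 equiv), 0 °C to rt, 24 h; then 1 M HCl; chromatography
Reagents that add atoms: prenyl bromide 2, CC(C)=CCBr
Why: Phenolate C-alkylation (nuclear prenylation): in water the phenoxide oxygens of 1 are hydrogen-bonded, so the allylic bromide is attacked by the two activated ring carbons C-3 and C-5 (C-6 is meta to both oxygens and inert), first giving 3 and 4 and then, from either, the same diprenyl ketone 5; no stereocentre is formed.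

Step 2
Reactants: 5 1-[2,4-dihydroxy-3,5-bis(3-methylbut-2-en-1-yl)phenyl]ethan-1-one; 6 veratraldehyde (3,4-dimethoxybenzaldehyde)
Product: 8 (E)-1-[2,4-dihydroxy-3,5-bis(3-methylbut-2-en-1-yl)phenyl]-3-(3,4-dimethoxyphenyl)prop-2-en-1-one, via aldol adduct 7 (not isolated)
Conditions: LiN(SiMe3)2 (4.2 equiv), THF, −78 °C, 1 h; then 6 (1.2 equiv), −78 °C to rt, 16 h; 1 M HCl to pH 5, 0 °C; chromatography
Reagents that add atoms: veratraldehyde 6, COc1ccc(C=O)cc1OC
Why: Claisen–Schmidt (crossed aldol) condensation run on the trilithium salt: LiN(SiMe3)2 deprotonates both phenols and the methyl ketone so that no protecting group is needed, the enolate adds to the non-enolisable aldehyde 6 to give aldolate 7, and E1cB loss of hydroxide on warming gives the conjugated, thermodynamically favoured E-chalcone 8, which destroys the transient stereocentre of 7.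

Step 3
Reactants: 8 (E)-1-[2,4-dihydroxy-3,5-bis(3-methylbut-2-en-1-yl)phenyl]-3-(3,4-dimethoxyphenyl)prop-2-en-1-one
Product: 9 (2S)-2-(3,4-dimethoxyphenyl)-7-hydroxy-6,8-bis(3-methylbut-2-en-1-yl)-2,3-dihydro-4H-chromen-4-one
Conditions: N-[3,5-bis(trifluoromethyl)phenyl]-N'-(9-deoxy-epi-quinidin-9-yl)thiourea (C29H28F6N4OS, 20 mol%), toluene (0.05 M), 4 Å MS, 30 °C, 72 h (chiral HPLC control); silica plug; recrystallise (heptane/EtOAc)
Reagents that add atoms: none
Why: Proposed new method: this extends the cinchona amine–thiourea-catalysed enantioselective intramolecular oxa-Michael cyclisation of 2'-hydroxychalcones (the closest known reaction type, best documented for α-ester-activated chalcones) to an unactivated, unprotected 6'-deoxychalcone, in which the thiourea N–H pair binds the enone carbonyl while the quinuclidine nitrogen takes the 2'-OH proton and delivers the phenoxide oxygen to the Si face of C-β within the chiral ion pair, creating C-2 as S in a 6-endo-trig closure, and protonation of the resulting enol gives the ketone without any reagent strong enough to reopen the ring.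

**Compound list**
1 | 2,4-dihydroxyacetophenone (1-(2,4-dihydroxyphenyl)ethan-1-one) | CC(=O)c1ccc(O)cc1O | starting material
2 | prenyl bromide (1-bromo-3-methylbut-2-ene) | CC(C)=CCBr | starting material
3 | 5-monoprenyl ketone, 1-[2,4-dihydroxy-5-(3-methylbut-2-en-1-yl)phenyl]ethan-1-one | CC(=O)c1cc(CC=C(C)C)c(O)cc1O | intermediate
4 | 3-monoprenyl ketone, 1-[2,4-dihydroxy-3-(3-methylbut-2-en-1-yl)phenyl]ethan-1-one | CC(=O)c1ccc(O)c(CC=C(C)C)c1O | intermediate
5 | 1-[2,4-dihydroxy-3,5-bis(3-methylbut-2-en-1-yl)phenyl]ethan-1-one | CC(=O)c1cc(CC=C(C)C)c(O)c(CC=C(C)C)c1O | intermediate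
6 | veratraldehyde (3,4-dimethoxybenzaldehyde) | COc1ccc(C=O)cc1OC | starting material
7 | aldol adduct, racemic 1-[2,4-dihydroxy-3,5-bis(3-methylbut-2-en-1-yl)phenyl]-3-(3,4-dimethoxyphenyl)-3-hydroxypropan-1-one | COc1ccc(C(O)CC(=O)c2cc(CC=C(C)C)c(O)c(CC=C(C)C)c2O)cc1OC | intermediate
8 | (E)-1-[2,4-dihydroxy-3,5-bis(3-methylbut-2-en-1-yl)phenyl]-3-(3,4-dimethoxyphenyl)prop-2-en-1-one (2',4'-dihydroxy-3,4-dimethoxy-3',5'-diprenylchalcone) | COc1ccc(/C=C/C(=O)c2cc(CC=C(C)C)c(O)c(CC=C(C)C)c2O)cc1OC | intermediate
9 | (2S)-2-(3,4-dimethoxyphenyl)-7-hydroxy-6,8-bis(3-methylbut-2-en-1-yl)-2,3-dihydro-4H-chromen-4-one (IN0946) | COc1ccc([C@@H]2CC(=O)c3cc(CC=C(C)C)c(O)c(CC=C(C)C)c3O2)cc1OC | target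

**Totals and risks**
Total step count: 3. Longest linear sequence: 3 steps (1 → 5 → 8 → 9).

Steps most likely to fail, most serious first:

Step 3 (rate and ee on a chalcone that lacks a 6'-oxygen and carries a free, acidic 4'-OH; slow equilibration through ring opening would erode ee). The run is stopped at the best ee by chiral HPLC and the catalyst removed on silica before crystallisation. Fallback, setting out from 8 and coming back at 9: close the ring without stereocontrol (NaOAc, EtOH, reflux) to racemic 2-(3,4-dimethoxyphenyl)-7-hydroxy-6,8-bis(3-methylbut-2-en-1-yl)chroman-4-one F4. Resolve it by preparative chiral chromatography (amylose tris(3,5-dimethylphenylcarbamate) phase, supercritical CO2/MeOH) to obtain 9. Reopen the unwanted (2R)-2-(3,4-dimethoxyphenyl)-7-hydroxy-6,8-bis(3-methylbut-2-en-1-yl)chroman-4-one F5 to 8 with KOH in aqueous EtOH for another cycle.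

Step 1 (expect roughly 15–25% of 5 beside O-prenyl ethers, residual monoprenyl ketones and some C-3 geminal diprenylation). Fallback, setting out from 1 and coming back at 5: iodinate C-3 and C-5 with I2/HIO3 in aqueous EtOH to give 1-(2,4-dihydroxy-3,5-diiodophenyl)ethan-1-one F1. Then attach both prenyl groups only where iodine sits by a double Suzuki–Miyaura coupling with prenylboronic acid pinacol ester (Pd(OAc)2, di-tert-butyl(2',4',6'-triisopropylbiphenyl-2-yl)phosphine for linear allyl transfer, K3PO4, THF/H2O, 40 °C), which gives 5.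

Step 2 (the hindered trianion may be poorly soluble and condense incompletely; any racemic flavanone formed on the quench must be removed on the column because it would dilute the ee of step 3). Fallback, setting out from 5 and coming back at 8: mask the non-chelated 4-OH with MOMCl/K2CO3 in acetone to give 1-[2-hydroxy-4-(methoxymethoxy)-3,5-bis(3-methylbut-2-en-1-yl)phenyl]ethan-1-one F2. Condense it with 6 under classical Claisen–Schmidt conditions (KOH, EtOH/H2O, rt) to give (E)-3-(3,4-dimethoxyphenyl)-1-[2-hydroxy-4-(methoxymethoxy)-3,5-bis(3-methylbut-2-en-1-yl)phenyl]prop-2-en-1-one F3. Remove the acetal with catalytic HCl in MeOH at rt to return 8.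

**Further compounds**
F1 | step 1 | 1-(2,4-dihydroxy-3,5-diiodophenyl)ethan-1-one | CC(=O)c1cc(I)c(O)c(I)c1O
F2 | step 2 | 1-[2-hydroxy-4-(methoxymethoxy)-3,5-bis(3-methylbut-2-en-1-yl)phenyl]ethan-1-one | CC(=O)c1cc(CC=C(C)C)c(OCOC)c(CC=C(C)C)c1O
F3 | step 2 | (E)-3-(3,4-dimethoxyphenyl)-1-[2-hydroxy-4-(methoxymethoxy)-3,5-bis(3-methylbut-2-en-1-yl)phenyl]prop-2-en-1-one | COCOc1c(CC=C(C)C)cc(C(=O)/C=C/c2ccc(OC)c(OC)c2)c(O)c1CC=C(C)C
F4 | step 3 | racemic 2-(3,4-dimethoxyphenyl)-7-hydroxy-6,8-bis(3-methylbut-2-en-1-yl)chroman-4-one | COc1ccc(C2CC(=O)c3cc(CC=C(C)C)c(O)c(CC=C(C)C)c3O2)cc1OC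
F5 | step 3 | (2R)-2-(3,4-dimethoxyphenyl)-7-hydroxy-6,8-bis(3-methylbut-2-en-1-yl)chroman-4-one | COc1ccc([C@H]2CC(=O)c3cc(CC=C(C)C)c(O)c(CC=C(C)C)c3O2)cc1OC
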